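Locants C1–C17 in names and comments are the cembrane locants of the target: ring C1–C14, C15 the α-carbon on C1, C16 the carbonyl, C17 the exocyclic methylene. Where a systematic ring name is used, the cembrane locants are added.

## Analysis of the target

Target 40 is a cembranolide: a 14-membered carbocycle C1–C14, cis-fused across C1–C14 to an α-methylene-γ-butyrolactone built from C15, C16, C17 and the C14 oxygen. It has seven stereocentres: a contiguous run C12 (S, methyl), C13 (R, free hydroxyl), C14 (R, lactone oxygen) and C1 (S); a trans-substituted trisubstituted epoxide at C3 (R)/C4 (R); and an isolated tertiary carbinol C8 (S) next to the Z-alkene C6=C7. In the extended chain C12–C13–C14 the methyl group and both oxygens are syn to one another and the hydrogens at C14 and C1 are cis, while C8 and the epoxide are too remote to control this cluster or to be controlled by it. The sensitive groups are the α-methylene lactone (bases, nucleophiles), the epoxide facing a free tertiary hydroxyl across the ring (acid, transannular opening), the tertiary allylic alcohol and the doubly allylic C5 methylene. The hard points are closing the 14-membered ring, fixing C1 and C14 in the absolute sense without a neighbouring controller, and addressing one alkene at a time among several. The strategy rests on one feature: C14 is a carbinol carbon whose neighbour C1 carries the branch C15(=C17)–C16, so C14–C1 is the homoallylic alcohol that a [2,3]-Wittig shift delivers. An oxygen bridge from C14 to C17 in the 17-membered ether 30 can therefore be contracted to carbocycle 32, with C12–C13 held as an alkyne that acidifies C14 and later supplies the C12/C13 stereocentres.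

## Retrosynthetic reasoning

**Epoxide last (40 ⇒ 39).** The C3–C4 epoxide is removed first because it would not survive the aluminium chemistry that sets C12. In 39 the C3=C4 alkene is the only electron-rich trisubstituted one: C15=C17 is conjugated to the lactone and C6=C7 is a hindered Z-alkene. A chiral-ketone-catalysed oxygen transfer has to deliver oxygen to one face of an E-alkene inside the macrocycle.

**Lactone C16–O bond (39 ⇒ 36).** Cutting the acyl–oxygen bond and lowering C16 to the alcohol gives tetraol 36. An allylic-selective oxidant then touches only the primary allylic C16 hydroxyl, and the C14 hydroxyl closes the fused five-membered lactol, which is oxidised on. Both silyl groups are removed before this point, so nothing has to be deprotected once the α-methylene lactone and the epoxide exist.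

**C12–CH3 and C13–O (36 ⇒ 35 ⇒ 34 ⇒ 33 ⇒ 32).** The C12 methyl bond is cut back to the cis-12,13-epoxide 34, opened at the carbon distal to the C14 hydroxyl with inversion. Epoxide 34 comes from Z-allylic alcohol 33 by hydroxyl-directed epoxidation, and 33 from alkyne 32 by semihydrogenation. One hydroxyl (C14) thus relays its configuration to C13 and C12, and the all-syn triad follows from Z geometry, threo epoxidation and anti opening.

**Key disconnection, C1–C14 (32 ⇒ 30).** The ring bond C1–C14 is cut and the oxygen of C14 is reconnected to C17, giving the 17-membered propargyl allyl ether 30. This is the only bond whose formation makes the carbocycle, both stereocentres C1 and C14, the C14 hydroxyl and the C15=C17 methylene at once. The forward step must deprotonate C14 selectively and in a defined absolute sense.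

**Ether O–C14 (30 ⇒ 29 ⇒ 28 ⇒ 27).** The large ring is opened at the C14–O bond to bromo alcohol 29: a primary allylic alkoxide (C17) displaces a primary propargylic bromide (C14). Bromide 28 and alcohol 27 differ only in functional group; the C17 hydroxyl is kept as a triethylsilyl ether until the C14 hydroxyl has been converted.

**C6=C7 (27 ⇒ 10 + 25).** The Z-alkene is cut into the non-enolisable α-silyloxy aldehyde 10 and phosphonium salt 25. This divides the chain into two fragments of similar size and puts the only pre-existing stereocentre (C8) next to the carbonyl, where Z-selectivity is high.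

**Fragment 10 (⇒ 1 + 6).** Cutting C11–C12 leads to iodide 5 and propargyl alcohol 6. Iodide 5 comes from (S)-linalool 1, which supplies C7–C11 with C8 in the correct configuration. Its trisubstituted alkene is cleaved to reveal C11 and its vinyl group is cut back to the C7 aldehyde, so C6 belongs to the other fragment.

**Fragment 25 (⇒ 20 + 21).** The C2–C3 bond and the C4 methyl are made together: methyl-metalation of but-3-yn-1-ol 21 gives the E-alkenyl metal (C3–C6 plus the methyl), which is coupled with allylic chloride 20 at C2. The skipped diene is thus made without ever passing through a β,γ-unsaturated carbonyl compound.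

**Fragment 20 (⇒ 11).** But-2-yne-1,4-diol 11 supplies C2, C1, C15 and C16 only. A four-carbon alkyne cannot also carry C17, so C17 is added to C15 through the Z-alkenyl iodide 14. Anti hydrometalation directed by the C2 hydroxyl fixes the new carbon cis to C2, which is the geometry the key step needs.

## Alternatives that were turned down

**Alternative 1:** The disconnection builds the cis-lactone on a five-membered carbocycle made of C1, C2, C3, C13 and C14 and later cleaves the extra C3–C13 bond. The forward key step is iodolactonisation of (S)-2-(cyclopent-2-en-1-yl)acetic acid A2: the carboxylate adds 5-exo to C14 anti to the iodonium ion and gives the cis-fused iodolactone A1 with iodine on C13.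
- For it: C1 and C14 come from one cheap chiral-pool centre, the cis fusion is geometrically enforced, no chiral reagent is needed, and the iodide is a handle for the C13 oxygen. On certainty of the C1/C14 configuration this route is stronger than the chosen one.
- Against it: A1 holds only seven of the twenty carbons. The template must be opened to two carbonyl termini that have to be told apart, C12/C13 need a further stereoselective C–C bond formation, and C8, both alkenes, the epoxide and an end-to-end 14-membered ring closure next to a lactone all remain.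
- Comparison: the chosen route gives up substrate control at C1/C14 and gains the ring, the C1–C14 bond and both centres in one contraction step from two fragments, with a shorter endgame.

**Alternative 2:** The disconnection cuts C4–C5 and the C4–O bond of the epoxide, starting from (R)-limonene A4 remapped so that its stereocentre becomes C1 and its isopropenyl group C15–C17. In the forward key step an allenyl Grignard reagent adds as a propargyl nucleophile to the C4 methyl ketone anti to a C3 mesylate, and the tertiary alkoxide displaces the mesylate with inversion to give the trans-epoxy alkyne A3.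
- For it: C1 and the C15–C17 unit come from the chiral pool, C3/C4 and the epoxide are set in one flask on an open chain, and the terminal alkyne is ready for extension to C6–C7. On the absolute configuration of C1 and on avoiding a late facial problem in a macrocycle it is stronger.
- Against it: the addition is controlled only by the mesylate-bearing C3, which must itself first be set relative to remote C1. The acid- and nucleophile-sensitive epoxide is then carried through every later step, ring closure included. In A3 C14 is a methylene, so the lactone oxygen must still be introduced next to C1 with cis control, and one isopropenyl methyl must be oxidised to the acid level.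
- Comparison: the chosen route makes the epoxide last, gets the C14 oxygen from the rearrangement itself and closes the ring in the same step.

**Alternative 3:** The disconnection is the C5–C6 bond, closed by an intramolecular fluoride-promoted coupling of a Z-alkenylsilicon unit tethered to the C8 oxygen as a five-membered siloxane with a C5 allylic carbonate under zerovalent palladium catalysis. Siloxane opening, ionisation of the carbonate, transmetalation and reductive elimination would give macrocycle A5 with the C8 hydroxyl released.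
- For it: the Z geometry of C6=C7 is locked by the siloxane ring and transferred with retention, ring closure and C8 deprotection coincide, and C1, C12, C13, C14 and the lactone are set beforehand on an open chain. On Z-alkene fidelity and on securing the C1/C14 cluster before cyclisation it is stronger.
- Against it: the allylpalladium intermediate has two termini (C5 and C3), so regiocontrol and retention of the C3=C4 E geometry are both needed in a 14-membered closure. Fluoride meets a lactone. After A5 the α-methylene group, the removal of a p-methoxybenzyl ether beside a skipped diene and the epoxidation remain, and the open-chain precursor carrying five stereocentres is long.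
- Comparison: the chosen route closes the carbocycle through a five-membered transition state inside an existing ring, with no allyl regiochemistry to control, and forms C1–C14 with its stereocentres in the same step.

Key step: step 20

## Route

Assumption on the chemistry: the enantiomer of bis(1-phenylethyl)amine is taken to be the one whose lithium amide removes the C14 proton that leads to the (14R) alcohol.

Step 1
Reactants: 1 (S)-linalool
Product: 2 (3S)-3,7-dimethyl-3-(triethylsilyloxy)octa-1,6-diene
Conditions: Et3SiOTf, 2,6-lutidine, CH2Cl2, −78 → 0 °C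
Reagents that add atoms: triethylsilyl triflate CC[Si](CC)(CC)OS(=O)(=O)C(F)(F)F
Why: Silylation of a tertiary allylic alcohol needs the silyl triflate; the stereocentre (the later C8) is not touched and is carried unchanged to the target.

Step 2
Reactants: 2 (3S)-3,7-dimethyl-3-(triethylsilyloxy)octa-1,6-diene
Product: 4 (4S)-4-methyl-4-(triethylsilyloxy)hex-5-en-1-ol, via aldehyde 3 (not isolated)
Conditions: O3 (1.0 equiv, dye indicator), CH2Cl2/MeOH, pyridine, −78 °C; then NaBH4, −78 → 0 °C
Reagents that add atoms: ozone [O-][O+]=O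
Why: Ozonolysis with reductive work-up; ozone attacks the electron-rich trisubstituted alkene much faster than the monosubstituted vinyl group, which is also deactivated by the allylic silyloxy group, and borohydride takes aldehyde 3 on to the C11 alcohol.

Step 3
Reactants: 4 (4S)-4-methyl-4-(triethylsilyloxy)hex-5-en-1-ol
Product: 5 (3S)-6-iodo-3-methyl-3-(triethylsilyloxy)hex-1-ene
Conditions: I2, PPh3, imidazole, CH2Cl2, 0 °C
Reagents that add atoms: iodine II
Why: Appel-type iodination of an unhindered primary alcohol; imidazole buffers the medium so the tertiary silyl ether survives.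

Step 4
Reactants: 5 (3S)-6-iodo-3-methyl-3-(triethylsilyloxy)hex-1-ene; 6 propargyl alcohol
Product: 8 (7S)-7-methyl-7-(triethylsilyloxy)non-8-en-2-yn-1-ol, via dilithio alkoxide 7 (not isolated)
Conditions: 6 (2.5 equiv), n-BuLi (5.0 equiv), THF/DMPU, −78 → −20 °C; then 5, → rt; H2O
Reagents that add atoms: none
Why: Acetylide alkylation; the carbon end of dianion 7 is far more nucleophilic than its alkoxide, so the C11–C12 bond forms by SN2 at the primary iodide and the C14 hydroxyl emerges free.

Step 5
Reactants: 8 (7S)-7-methyl-7-(triethylsilyloxy)non-8-en-2-yn-1-ol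
Product: 10 (2S)-8-hydroxy-2-methyl-2-(triethylsilyloxy)oct-6-ynal, via diol 9 (not isolated)
Conditions: OsO4 (2 mol %), NaIO4 (3 equiv), 2,6-lutidine, dioxane/H2O, rt
Reagents that add atoms: osmium tetroxide O=[Os](=O)(=O)=O; sodium periodate [Na+].[O-]I(=O)(=O)=O
Why: Lemieux–Johnson cleavage; OsO4 dihydroxylates the only alkene and periodate cleaves diol 9, the alkyne is inert, and the α-quaternary aldehyde (C7) can neither enolise nor epimerise.

Step 6
Reactants: 11 but-2-yne-1,4-diol
Product: 12 4-(tert-butyldimethylsilyloxy)but-2-yn-1-ol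
Conditions: 11 (3 equiv), t-BuMe2SiCl (1 equiv), imidazole, DMF, 0 °C
Reagents that add atoms: tert-butyldimethylsilyl chloride CC(C)(C)[Si](C)(C)Cl
Why: Statistical monosilylation with the symmetric diol in excess; the silylated oxygen becomes the C16 oxygen.

Step 7
Reactants: 12 4-(tert-butyldimethylsilyloxy)but-2-yn-1-ol
Product: 14 (Z)-4-(tert-butyldimethylsilyloxy)-3-iodobut-2-en-1-ol, via cyclic alkenylalanate 13 (not isolated)
Conditions: NaAlH2(OCH2CH2OMe)2 (1.5 equiv), THF, 0 °C → rt; EtOAc; then I2, −78 → 0 °C
Reagents that add atoms: iodine II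
Why: Hydroxyl-directed trans-hydroalumination of a propargylic alcohol puts aluminium on the distal alkyne carbon (C15) in the five-membered alanate 13; iodinolysis with retention gives the Z-iodide, so whatever replaces iodine will be cis to C2.

Step 8
Reactants: 14 (Z)-4-(tert-butyldimethylsilyloxy)-3-iodobut-2-en-1-ol
Product: 15 (Z)-4-(tert-butyldimethylsilyloxy)-3-iodobut-2-en-1-yl pivalate
Conditions: t-BuCOCl, pyridine, DMAP (cat.), CH2Cl2, 0 °C
Reagents that add atoms: pivaloyl chloride CC(C)(C)C(=O)Cl
Why: Acylation of the C2 hydroxyl; an allylic pivalate ionises only slowly with zerovalent palladium and does not migrate to a neighbouring hydroxyl, both of which matter in step 9.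

Step 9
Reactants: 15 (Z)-4-(tert-butyldimethylsilyloxy)-3-iodobut-2-en-1-yl pivalate
Product: 16 (E)-4-(tert-butyldimethylsilyloxy)-3-(hydroxymethyl)but-2-en-1-yl pivalate
Conditions: Bu3SnCH2OH (1.3 equiv), Pd(PPh3)4 (5 mol %), dioxane, 90 °C
Reagents that add atoms: (tributylstannyl)methanol CCCC[Sn](CCCC)(CCCC)CO
Why: Migita–Kosugi–Stille coupling of an alkenyl iodide with an α-oxygenated alkylstannane proceeds with retention, so the new hydroxymethyl carbon (C17) sits cis to C2 and the silyloxymethyl carbon (C16) trans to it.

Step 10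
Reactants: 16 (E)-4-(tert-butyldimethylsilyloxy)-3-(hydroxymethyl)but-2-en-1-yl pivalate
Product: 17 (E)-4-(tert-butyldimethylsilyloxy)-3-[(triethylsilyloxy)methyl]but-2-en-1-yl pivalate
Conditions: Et3SiCl, imidazole, CH2Cl2, 0 °C
Reagents that add atoms: triethylsilyl chloride CC[Si](CC)(CC)Cl
Why: Silylation of the primary allylic C17 hydroxyl; the triethylsilyl ether can later be removed in the presence of the tert-butyldimethylsilyl ether at C16.

Step 11
Reactants: 17 (E)-4-(tert-butyldimethylsilyloxy)-3-[(triethylsilyloxy)methyl]but-2-en-1-yl pivalate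
Product: 18 (E)-4-(tert-butyldimethylsilyloxy)-3-[(triethylsilyloxy)methyl]but-2-en-1-ol
Conditions: i-Bu2AlH (2.2 equiv), CH2Cl2, −78 °C; aq. potassium sodium tartrate
Reagents that add atoms: none

Why: Reductive cleavage of the pivalate under non-basic, non-acidic conditions that leave both silyl ethers in place.

Step 12
Reactants: 18 (E)-4-(tert-butyldimethylsilyloxy)-3-[(triethylsilyloxy)methyl]but-2-en-1-ol
Product: 20 (E)-1-(tert-butyldimethylsilyloxy)-4-chloro-2-[(triethylsilyloxy)methyl]but-2-ene, via mesylate 19 (not isolated)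
Conditions: MeSO2Cl, 2,4,6-collidine, LiCl, DMF, 0 °C
Reagents that add atoms: lithium chloride [Li+].[Cl-]; methanesulfonyl chloride CS(=O)(=O)Cl
Why: Mesylation and in-situ SN2 displacement by chloride at the primary allylic C2 without allylic transposition; the chloride is used at once.

Step 13
Reactants: 21 but-3-yn-1-ol; 20 (E)-1-(tert-butyldimethylsilyloxy)-4-chloro-2-[(triethylsilyloxy)methyl]but-2-ene
Product: 23 (3E,6E)-8-(tert-butyldimethylsilyloxy)-3-methyl-7-[(triethylsilyloxy)methyl]octa-3,6-dien-1-ol, via alkenylalane 22 (not isolated)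
Conditions: 21 (1.5 equiv), Me3Al (4.5 equiv), Cp2ZrCl2 (0.4 equiv), CH2Cl2, 0 °C → rt; then 20, Pd(PPh3)4 (5 mol %), THF, rt
Reagents that add atoms: trimethylaluminium C[Al](C)C
Why: Zirconium-catalysed syn-carboalumination of the terminal alkyne (Negishi) puts methyl on C4 and aluminium on C3 with E geometry; palladium-catalysed alkenyl–allyl coupling then joins C3 to the unsubstituted allyl terminus C2 with retention of both alkene geometries.

Step 14
Reactants: 23 (3E,6E)-8-(tert-butyldimethylsilyloxy)-3-methyl-7-[(triethylsilyloxy)methyl]octa-3,6-dien-1-ol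
Product: 24 (2E,5E)-1-(tert-butyldimethylsilyloxy)-8-iodo-6-methyl-2-[(triethylsilyloxy)methyl]octa-2,5-diene
Conditions: I2, PPh3, imidazole, CH2Cl2, 0 °C
Reagents that add atoms: iodine II
Why: Appel-type iodination of the primary homoallylic C6 alcohol under buffered conditions that spare both silyl ethers.

Step 15
Reactants: 24 (2E,5E)-1-(tert-butyldimethylsilyloxy)-8-iodo-6-methyl-2-[(triethylsilyloxy)methyl]octa-2,5-diene
Product: 25 [(3E,6E)-8-(tert-butyldimethylsilyloxy)-3-methyl-7-[(triethylsilyloxy)methyl]octa-3,6-dien-1-yl]triphenylphosphonium iodide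
Conditions: PPh3 (1.5 equiv), i-Pr2NEt (0.1 equiv), MeCN, 70 °C
Reagents that add atoms: triphenylphosphine c1ccc(cc1)P(c1ccccc1)c1ccccc1
Why: SN2 quaternisation of a primary iodide; homoallylic phosphonium salts of this kind are standard precursors of skipped dienes.

Step 16
Reactants: 25 [(3E,6E)-8-(tert-butyldimethylsilyloxy)-3-methyl-7-[(triethylsilyloxy)methyl]octa-3,6-dien-1-yl]triphenylphosphonium iodide; 10 (2S)-8-hydroxy-2-methyl-2-(triethylsilyloxy)oct-6-ynal
Product: 27 (7S,8Z,11E,14E)-16-(tert-butyldimethylsilyloxy)-7,11-dimethyl-7-(triethylsilyloxy)-15-[(triethylsilyloxy)methyl]hexadeca-8,11,14-trien-2-yn-1-ol, via ylide 26 (not isolated)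
Conditions: 25 (1.15 equiv), NaN(SiMe3)2 (2.2 equiv), THF, −78 → 0 °C; then 10, −78 °C → rt; H2O
Reagents that add atoms: none
Why: Wittig olefination with a non-stabilised ylide under lithium-free conditions gives the Z-alkene C6=C7, and an α-alkoxy aldehyde reinforces this; the second equivalent of base only holds the C14 hydroxyl as its alkoxide, and aldehyde 10 has no α-hydrogen to lose.

Step 17
Reactants: 27 (7S,8Z,11E,14E)-16-(tert-butyldimethylsilyloxy)-7,11-dimethyl-7-(triethylsilyloxy)-15-[(triethylsilyloxy)methyl]hexadeca-8,11,14-trien-2-yn-1-ol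
Product: 28 (7S,8Z,11E,14E)-1-bromo-16-(tert-butyldimethylsilyloxy)-7,11-dimethyl-7-(triethylsilyloxy)-15-[(triethylsilyloxy)methyl]hexadeca-8,11,14-trien-2-yne
Conditions: CBr4 (1.3 equiv), PPh3 (1.4 equiv), 2,6-lutidine (0.2 equiv), CH2Cl2, −20 → 0 °C
Reagents that add atoms: carbon tetrabromide BrC(Br)(Br)Br
Why: Appel bromination of the only free hydroxyl (C14) gives the primary propargylic bromide; the buffered conditions leave the three silyl ethers intact.

Step 18
Reactants: 28 (7S,8Z,11E,14E)-1-bromo-16-(tert-butyldimethylsilyloxy)-7,11-dimethyl-7-(triethylsilyloxy)-15-[(triethylsilyloxy)methyl]hexadeca-8,11,14-trien-2-yne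
Product: 29 (2E,5E,8Z,10S)-16-bromo-2-[(tert-butyldimethylsilyloxy)methyl]-6,10-dimethyl-10-(triethylsilyloxy)hexadeca-2,5,8-trien-14-yn-1-ol
Conditions: pyridinium p-toluenesulfonate (0.1 equiv), MeOH/CH2Cl2, 0 °C
Reagents that add atoms: none
Why: Acid-catalysed methanolysis removes the primary allylic triethylsilyl ether (C17) much faster than the primary tert-butyldimethylsilyl ether (C16) or the hindered tertiary triethylsilyl ether (C8); the propargylic bromide does not solvolyse at this temperature.

Step 19
Reactants: 29 (2E,5E,8Z,10S)-16-bromo-2-[(tert-butyldimethylsilyloxy)methyl]-6,10-dimethyl-10-(triethylsilyloxy)hexadeca-2,5,8-trien-14-yn-1-ol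
Product: 30 (8S,9Z,12E,15E)-16-[(tert-butyldimethylsilyloxy)methyl]-8,12-dimethyl-8-(triethylsilyloxy)-1-oxacycloheptadeca-9,12,15-trien-3-yne
Conditions: NaH (3 equiv), THF, 50 °C, slow addition of 29 to a final concentration of about 1 mM
Reagents that add atoms: none
Why: Intramolecular Williamson etherification; a primary allylic alkoxide displaces a primary propargylic bromide, and the alkyne and three alkenes stiffen the chain so that 17-membered ring closure competes with oligomerisation at high dilution.

Step 20
Reactants: 30 (8S,9Z,12E,15E)-16-[(tert-butyldimethylsilyloxy)methyl]-8,12-dimethyl-8-(triethylsilyloxy)-1-oxacycloheptadeca-9,12,15-trien-3-yne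
Product: 32 (1R,7S,8Z,11E,14S)-14-[3-(tert-butyldimethylsilyloxy)prop-1-en-2-yl]-7,11-dimethyl-7-(triethylsilyloxy)cyclotetradeca-8,11-dien-2-yn-1-ol, via lithiated ether 31 (not isolated)
Conditions: C2-symmetric bis(1-phenylethyl)amine (3.3 equiv, the enantiomer that delivers the required C14 configuration), n-BuLi (3.0 equiv), THF, 0 °C; then 30, −78 → −25 °C; H2O
Reagents that add atoms: none
Why: The amide removes one of the two C14 protons, the most acidic in 30 because carbanion 31 is propargylic and α to oxygen, and 31 attacks C1 through a five-membered envelope transition state in which C14–C1 forms, O–C17 breaks and the double bond moves from C1=C15 to C15=C17. This is the [2,3]-Wittig rearrangement of a propargyl allyl ether in its ring-contracting form, a known route from macrocyclic propargyl allyl ethers to 14-membered carbocyclic homoallylic alcohols. The carbocycle is closed by contraction of the 17-membered ring, a transannular bond formation between atoms held apart only by the O–C17–C15 bridge, not by an end-to-end cyclisation. C14 (cembrane 14R, ring locant 1R) is set by the chiral base, which chooses the proton to be removed, the lithiated centre rearranging at low temperature before it can invert. C1 (cembrane 1S) is set relative to C14 by the alkene geometry: with C17 cis to C2 the alkynyl group lies exo on the envelope and the C14 oxygen ends up syn to C2, the relationship required for the cis-fused lactone. The step needs deprotonation at C14 and not at C17, C2 or C5 (secured by the alkyne and the low temperature), a [2,3] and not a [1,2] shift (secured by the concerted path and the low temperature), and control by the base independent of remote C8, which nothing in the substrate supports.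

Step 21
Reactants: 32 (1R,7S,8Z,11E,14S)-14-[3-(tert-butyldimethylsilyloxy)prop-1-en-2-yl]-7,11-dimethyl-7-(triethylsilyloxy)cyclotetradeca-8,11-dien-2-yn-1-ol
Product: 33 (1S,2Z,7S,8Z,11E,14S)-14-[3-(tert-butyldimethylsilyloxy)prop-1-en-2-yl]-7,11-dimethyl-7-(triethylsilyloxy)cyclotetradeca-2,8,11-trien-1-ol
Conditions: H2 (1 atm), Pd/CaCO3 poisoned with Pb(OAc)2, quinoline, EtOAc/hexane, rt, stopped after 1 equiv of H2
Reagents that add atoms: none
Why: Lindlar semihydrogenation gives the Z-alkene C12=C13 by syn addition and leaves the existing alkenes alone; the C14 descriptor changes from R to S only because the ligand priorities change.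

Step 22
Reactants: 33 (1S,2Z,7S,8Z,11E,14S)-14-[3-(tert-butyldimethylsilyloxy)prop-1-en-2-yl]-7,11-dimethyl-7-(triethylsilyloxy)cyclotetradeca-2,8,11-trien-1-ol
Product: 34 (1S,8S,12R,13S,14R)-12,13-epoxy-14-hydroxy-(3E,6Z)-diene (cembrane locants; cis-epoxide syn to the C14 hydroxyl; C8 triethylsilyloxy; C1 bearing 3-(tert-butyldimethylsilyloxy)prop-1-en-2-yl)
Conditions: VO(acac)2 (5 mol %), t-BuOOH (1.3 equiv, in decane), CH2Cl2, 0 °C → rt
Reagents that add atoms: tert-butyl hydroperoxide CC(C)(C)OO
Why: Hydroxyl-directed vanadium-catalysed epoxidation touches only the allylic alkene C12=C13. With a Z-alkene, A(1,3) strain puts the C14 hydrogen in the alkene plane, so oxygen arrives on the hydroxyl face (threo), which is also the outer face of the ring. The homoallylic C15=C17 alkene reacts much more slowly.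

Step 23
Reactants: 34 (1S,8S,12R,13S,14R)-12,13-epoxy-14-hydroxy-(3E,6Z)-diene
Product: 35 (1R,2R,3S,7S,8Z,11E,14S)-14-[3-(tert-butyldimethylsilyloxy)prop-1-en-2-yl]-3,7,11-trimethyl-7-(triethylsilyloxy)cyclotetradeca-8,11-diene-1,2-diol
Conditions: Me3Al (4 equiv), hexane/CH2Cl2, −20 → 0 °C; aq. potassium sodium tartrate
Reagents that add atoms: trimethylaluminium C[Al](C)C
Why: Trialkylaluminium opening of a 2,3-epoxy alcohol: the aluminium alkoxide at C14 activates the epoxide and methyl is delivered to the distal carbon C12 with inversion, so C13 keeps its oxygen and the methyl at C12 is syn to it, giving cembrane (12S,13R).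

Step 24
Reactants: 35 (1R,2R,3S,7S,8Z,11E,14S)-14-[3-(tert-butyldimethylsilyloxy)prop-1-en-2-yl]-3,7,11-trimethyl-7-(triethylsilyloxy)cyclotetradeca-8,11-diene-1,2-diol
Product: 36 (1R,2R,3S,7S,8Z,11E,14S)-14-(3-hydroxyprop-1-en-2-yl)-3,7,11-trimethylcyclotetradeca-8,11-diene-1,2,7-triol
Conditions: Bu4NF (4 equiv), THF, rt
Reagents that add atoms: none
Why: Fluoride removes both silyl ethers at a stage where the molecule has no base- or acid-sensitive group, so nothing needs deprotecting after the lactone and epoxide are in place.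

Step 25
Reactants: 36 (1R,2R,3S,7S,8Z,11E,14S)-14-(3-hydroxyprop-1-en-2-yl)-3,7,11-trimethylcyclotetradeca-8,11-diene-1,2,7-triol
Product: 39 (1S,3E,6Z,8S,12S,13R,14R)-8,13-dihydroxycembra-3,6,15(17)-trien-16,14-olide, via enal 37 (not isolated), via lactol 38 (not isolated)
Conditions: MnO2 (activated, 25 equiv), CH2Cl2, rt
Reagents that add atoms: none
Why: MnO2 oxidises only the primary allylic C16 hydroxyl to enal 37, the C14 hydroxyl closes the fused five-membered lactol 38 and the allylic lactol is oxidised to the lactone (oxidative lactonisation of a 2-methylene-1,4-diol). The six-membered lactol through the C13 hydroxyl would be a bridged bicycle sharing C13, C14 and C1 with the macrocycle and should form more slowly and be less stable. The cis ring fusion is already fixed by C1 and C14.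

Step 26
Reactants: 39 (1S,3E,6Z,8S,12S,13R,14R)-8,13-dihydroxycembra-3,6,15(17)-trien-16,14-olide
Product: 40 (1S,3R,4R,6Z,8S,12S,13R,14R)-3,4-epoxy-8,13-dihydroxycembra-6,15(17)-dien-16,14-olide
Conditions: 1,2:4,5-di-O-isopropylidene-β-D-erythro-2,3-hexodiulo-2,6-pyranose (0.5 equiv), KHSO5 (as 2KHSO5·KHSO4·K2SO4), K2CO3, Bu4NHSO4 (cat.), aq. Na2B4O7/Na2EDTA buffer (pH about 10), MeCN/CH2(OMe)2, −5 °C
Reagents that add atoms: potassium peroxymonosulfate [K+].[O-]S(=O)(=O)OO
Why: Shi epoxidation: the dioxirane of the D-fructose-derived ketone transfers oxygen through a spiro transition state to the face of an E-trisubstituted alkene that gives the (R,R)-epoxide, here (3R,4R). C3=C4 is the most electron-rich alkene, C15=C17 is deactivated by the lactone carbonyl, and C6=C7 is a Z-alkene beside a quaternary carbon.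

## Compound list

1 | (S)-linalool, (3S)-3,7-dimethylocta-1,6-dien-3-ol | C=C[C@@](C)(O)CCC=C(C)C | starting material
2 | (3S)-3,7-dimethyl-3-(triethylsilyloxy)octa-1,6-diene | C=C[C@@](C)(O[Si](CC)(CC)CC)CCC=C(C)C | intermediate
3 | (4S)-4-methyl-4-(triethylsilyloxy)hex-5-enal (not isolated) | C=C[C@@](C)(O[Si](CC)(CC)CC)CCC=O | intermediate
4 | (4S)-4-methyl-4-(triethylsilyloxy)hex-5-en-1-ol | C=C[C@@](C)(O[Si](CC)(CC)CC)CCCO | intermediate
5 | (3S)-6-iodo-3-methyl-3-(triethylsilyloxy)hex-1-ene | C=C[C@@](C)(O[Si](CC)(CC)CC)CCCI | intermediate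
6 | propargyl alcohol (prop-2-yn-1-ol) | C#CCO | starting material
7 | dilithio alkoxide of prop-2-yn-1-ol (not isolated) | [Li]C#CCO[Li] | intermediate
8 | (7S)-7-methyl-7-(triethylsilyloxy)non-8-en-2-yn-1-ol | C=C[C@@](C)(O[Si](CC)(CC)CC)CCCC#CCO | intermediate
9 | (3S)-3-methyl-3-(triethylsilyloxy)non-7-yne-1,2,9-triol, C2 epimers (not isolated) | OCC(O)[C@@](C)(O[Si](CC)(CC)CC)CCCC#CCO | intermediate
10 | (2S)-8-hydroxy-2-methyl-2-(triethylsilyloxy)oct-6-ynal | O=C[C@@](C)(O[Si](CC)(CC)CC)CCCC#CCO | intermediate
11 | but-2-yne-1,4-diol | OCC#CCO | starting material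
12 | 4-(tert-butyldimethylsilyloxy)but-2-yn-1-ol | OCC#CCO[Si](C)(C)C(C)(C)C | intermediate
13 | sodium cyclic alkenylalanate: 2,2-bis(2-methoxyethoxy)-3-[(tert-butyldimethylsilyloxy)methyl]-2,5-dihydro-1,2-oxaluminol-2-uide (not isolated) | [Na+].COCCO[Al-]1(OCCOC)OCC=C1CO[Si](C)(C)C(C)(C)C | intermediate
14 | (Z)-4-(tert-butyldimethylsilyloxy)-3-iodobut-2-en-1-ol | OC/C=C(\I)CO[Si](C)(C)C(C)(C)C | intermediate
15 | (Z)-4-(tert-butyldimethylsilyloxy)-3-iodobut-2-en-1-yl pivalate | CC(C)(C)C(=O)OC/C=C(\I)CO[Si](C)(C)C(C)(C)C | intermediate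
16 | (E)-4-(tert-butyldimethylsilyloxy)-3-(hydroxymethyl)but-2-en-1-yl pivalate (hydroxymethyl cis to the pivaloyloxymethyl group) | CC(C)(C)C(=O)OC/C=C(\CO)CO[Si](C)(C)C(C)(C)C | intermediate
17 | (E)-4-(tert-butyldimethylsilyloxy)-3-[(triethylsilyloxy)methyl]but-2-en-1-yl pivalate | CC(C)(C)C(=O)OC/C=C(\CO[Si](CC)(CC)CC)CO[Si](C)(C)C(C)(C)C | intermediate
18 | (E)-4-(tert-butyldimethylsilyloxy)-3-[(triethylsilyloxy)methyl]but-2-en-1-ol | OC/C=C(\CO[Si](CC)(CC)CC)CO[Si](C)(C)C(C)(C)C | intermediate
19 | methanesulfonate of 18 (not isolated) | CS(=O)(=O)OC/C=C(\CO[Si](CC)(CC)CC)CO[Si](C)(C)C(C)(C)C | intermediate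
20 | (E)-1-(tert-butyldimethylsilyloxy)-4-chloro-2-[(triethylsilyloxy)methyl]but-2-ene (chloromethyl cis to the triethylsilyloxymethyl group) | ClC/C=C(\CO[Si](CC)(CC)CC)CO[Si](C)(C)C(C)(C)C | intermediate
21 | but-3-yn-1-ol | C#CCCO | starting material
22 | (E)-alkenylalane: dimethyl[(E)-4-(dimethylaluminiooxy)-2-methylbut-1-en-1-yl]aluminium (not isolated) | C[Al](C)/C=C(\C)CCO[Al](C)C | intermediate
23 | (3E,6E)-8-(tert-butyldimethylsilyloxy)-3-methyl-7-[(triethylsilyloxy)methyl]octa-3,6-dien-1-ol | OCC/C(C)=C/C/C=C(/CO[Si](C)(C)C(C)(C)C)CO[Si](CC)(CC)CC | intermediate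
24 | (2E,5E)-1-(tert-butyldimethylsilyloxy)-8-iodo-6-methyl-2-[(triethylsilyloxy)methyl]octa-2,5-diene | ICC/C(C)=C/C/C=C(/CO[Si](C)(C)C(C)(C)C)CO[Si](CC)(CC)CC | intermediate
25 | [(3E,6E)-8-(tert-butyldimethylsilyloxy)-3-methyl-7-[(triethylsilyloxy)methyl]octa-3,6-dien-1-yl]triphenylphosphonium iodide | [I-].c1ccc(cc1)[P+](c1ccccc1)(c1ccccc1)CC/C(C)=C/C/C=C(/CO[Si](C)(C)C(C)(C)C)CO[Si](CC)(CC)CC | intermediate
26 | ylide of 25 (not isolated) | c1ccc(cc1)P(c1ccccc1)(c1ccccc1)=CC/C(C)=C/C/C=C(/CO[Si](C)(C)C(C)(C)C)CO[Si](CC)(CC)CC | intermediate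
27 | (7S,8Z,11E,14E)-16-(tert-butyldimethylsilyloxy)-7,11-dimethyl-7-(triethylsilyloxy)-15-[(triethylsilyloxy)methyl]hexadeca-8,11,14-trien-2-yn-1-ol | OCC#CCCC[C@](C)(O[Si](CC)(CC)CC)/C=C\C/C(C)=C/C/C=C(/CO[Si](C)(C)C(C)(C)C)CO[Si](CC)(CC)CC | intermediate
28 | (7S,8Z,11E,14E)-1-bromo-16-(tert-butyldimethylsilyloxy)-7,11-dimethyl-7-(triethylsilyloxy)-15-[(triethylsilyloxy)methyl]hexadeca-8,11,14-trien-2-yne | BrCC#CCCC[C@](C)(O[Si](CC)(CC)CC)/C=C\C/C(C)=C/C/C=C(/CO[Si](C)(C)C(C)(C)C)CO[Si](CC)(CC)CC | intermediate
29 | (2E,5E,8Z,10S)-16-bromo-2-[(tert-butyldimethylsilyloxy)methyl]-6,10-dimethyl-10-(triethylsilyloxy)hexadeca-2,5,8-trien-14-yn-1-ol | BrCC#CCCC[C@](C)(O[Si](CC)(CC)CC)/C=C\C/C(C)=C/C/C=C(/CO[Si](C)(C)C(C)(C)C)CO | intermediate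
30 | (8S,9Z,12E,15E)-16-[(tert-butyldimethylsilyloxy)methyl]-8,12-dimethyl-8-(triethylsilyloxy)-1-oxacycloheptadeca-9,12,15-trien-3-yne (17-membered C14–O–C17 ether) | O1CC#CCCC[C@](C)(O[Si](CC)(CC)CC)/C=C\C/C(C)=C/C/C=C(/CO[Si](C)(C)C(C)(C)C)C1 | intermediate
31 | C14-lithiated 30 (2-lithio-1-oxacycloheptadecatrienyne; not isolated) | O1C([Li])C#CCCC[C@](C)(O[Si](CC)(CC)CC)/C=C\C/C(C)=C/C/C=C(/CO[Si](C)(C)C(C)(C)C)C1 | intermediate
32 | (1R,7S,8Z,11E,14S)-14-[3-(tert-butyldimethylsilyloxy)prop-1-en-2-yl]-7,11-dimethyl-7-(triethylsilyloxy)cyclotetradeca-8,11-dien-2-yn-1-ol (cembrane 1S,8S,14R) | O[C@H]1C#CCCC[C@](C)(O[Si](CC)(CC)CC)/C=C\C/C(C)=C/C[C@H]1C(=C)CO[Si](C)(C)C(C)(C)C | intermediate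
33 | (1S,2Z,7S,8Z,11E,14S)-14-[3-(tert-butyldimethylsilyloxy)prop-1-en-2-yl]-7,11-dimethyl-7-(triethylsilyloxy)cyclotetradeca-2,8,11-trien-1-ol | O[C@H]1/C=C\CCC[C@](C)(O[Si](CC)(CC)CC)/C=C\C/C(C)=C/C[C@H]1C(=C)CO[Si](C)(C)C(C)(C)C | intermediate
34 | (1S,8S,12R,13S,14R)-12,13-epoxy-14-hydroxy-(3E,6Z)-diene, cembrane locants (cis-epoxide syn to the C14 hydroxyl; C8 triethylsilyloxy; C1 bearing 3-(tert-butyldimethylsilyloxy)prop-1-en-2-yl) | O[C@H]1[C@@H]2O[C@@H]2CCC[C@](C)(O[Si](CC)(CC)CC)/C=C\C/C(C)=C/C[C@H]1C(=C)CO[Si](C)(C)C(C)(C)C | intermediate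
35 | (1R,2R,3S,7S,8Z,11E,14S)-14-[3-(tert-butyldimethylsilyloxy)prop-1-en-2-yl]-3,7,11-trimethyl-7-(triethylsilyloxy)cyclotetradeca-8,11-diene-1,2-diol (cembrane 1S,8S,12S,13R,14R) | O[C@H]1[C@H](O)[C@@H](C)CCC[C@](C)(O[Si](CC)(CC)CC)/C=C\C/C(C)=C/C[C@H]1C(=C)CO[Si](C)(C)C(C)(C)C | intermediate
36 | (1R,2R,3S,7S,8Z,11E,14S)-14-(3-hydroxyprop-1-en-2-yl)-3,7,11-trimethylcyclotetradeca-8,11-diene-1,2,7-triol | O[C@H]1[C@H](O)[C@@H](C)CCC[C@](C)(O)/C=C\C/C(C)=C/C[C@H]1C(=C)CO | intermediate
37 | C16 aldehyde of 36 (2-substituted propenal; other centres as in 36; not isolated) | O[C@H]1[C@H](O)[C@@H](C)CCC[C@](C)(O)/C=C\C/C(C)=C/C[C@H]1C(=C)C=O | intermediate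
38 | five-membered lactol between C16 and the C14 oxygen (anomers; not isolated) | C=C1C(O)O[C@H]2[C@H](O)[C@@H](C)CCC[C@](C)(O)/C=C\C/C(C)=C/C[C@@H]12 | intermediate
39 | (1S,3E,6Z,8S,12S,13R,14R)-8,13-dihydroxycembra-3,6,15(17)-trien-16,14-olide | C=C1C(=O)O[C@H]2[C@H](O)[C@@H](C)CCC[C@](C)(O)/C=C\C/C(C)=C/C[C@@H]12 | intermediate
40 | (1S,3R,4R,6Z,8S,12S,13R,14R)-3,4-epoxy-8,13-dihydroxycembra-6,15(17)-dien-16,14-olide | C=C1C(=O)O[C@H]2[C@H](O)[C@@H](C)CCC[C@](C)(O)/C=C\C[C@@]3(C)O[C@@H]3C[C@@H]12 | target

## Step count and least certain steps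

Total: 26 steps. Longest linear sequence: 21 steps (11 → 40, steps 6–26); the linalool branch (steps 1–5) joins at step 16.

**Step 20 (key step).** The most likely failure is weak discrimination between the two C14 protons by the chiral amide. The ring is large and flexible and C8 is too far away to help, so the product could form as a mixture of the two syn diastereomers that differ at C1 and C14 together. Competing [1,2] shift or deprotonation at C17 is a lesser concern at low temperature. Fallback: the rearrangement is run on 30 with an achiral amide (LDA), which still gives only the syn pair, that is 32 and its (1R,14S)-diastereomer (cembrane locants) F1. The mixture is esterified with (S)-O-methylmandelic acid (DCC, DMAP) to the mandelate of 32 F2 and the mandelate of the diastereomer F3, which now differ at a stereocentre next to C14 and are separated by chromatography. Methanolysis of F2 (K2CO3, MeOH) returns 32.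

**Step 19.** Intermolecular etherification (oligomerisation) may outrun the 17-membered ring closure, and the alkoxide may attack the propargylic bromide in the SN2′ sense. Fallback by ring-closing alkyne metathesis, which forms the C12≡C13 bond instead of the C14–O bond:
- Iodide 5 is alkylated with 1-propynyllithium to (3S)-3-methyl-3-(triethylsilyloxy)non-1-en-7-yne F4 and cleaved (OsO4, NaIO4) to (2S)-2-methyl-2-(triethylsilyloxy)oct-6-ynal F5.
- Wittig reaction of F5 with ylide 26 gives the methyl-capped Z-olefin F6 (27 with CH3 in place of CH2OH).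
- Selective removal of the C17 triethylsilyl group (pyridinium p-toluenesulfonate, MeOH) gives allylic alcohol F7, which is etherified with 1-bromobut-2-yne (NaH) to the but-2-ynyl ether F8.
- The molybdenum alkylidyne (4-MeOC6H4)C≡Mo(OSiPh3)3 with 5 Å molecular sieves in toluene closes F8 with loss of but-2-yne and returns the route at 30.

**Step 23.** Opening may not be regioselective for C12, and Lewis-acid-induced hydride shift or ionisation at the tertiary allylic silyl ether may compete. Fallback in which the methyl group is introduced first and the epoxide is opened by hydride: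
- From 32, NaAlH2(OCH2CH2OMe)2 then I2 gives the (12Z)-12-iodo allylic alcohol F9.
- Me2CuLi converts F9 into the (12E)-12-methyl allylic alcohol F10 (methyl cis to C14).
- VO(acac)2/t-BuOOH gives the threo 12,13-epoxy alcohol F11.
- LiBH4/Ti(OiPr)4 delivers hydride to C12 with inversion and returns the route at 35.

**Step 25.** The C13 hydroxyl may compete with the C14 hydroxyl in lactol formation, leading to the six-membered lactone. Fallback in which C13 and C14 are masked and the lactone is closed from the acid:
- Diol 35 is converted into its 13,14-acetonide F12 (2-methoxypropene, pyridinium p-toluenesulfonate).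
- Bu4NF gives the diol F13, MnO2 the enal F14, and NaClO2/NaH2PO4/2-methylbut-2-ene the acrylic acid F15.
- Aqueous acetic acid removes the acetonide from F15; the 4-hydroxy acid closes to the five-membered lactone, which is favoured over the six-membered one both in rate and at equilibrium, and the route returns at 39.

**Step 26.** The ring's own facial bias may override the catalyst, the basic aqueous oxidant may erode the α-methylene lactone, or the freed C8 hydroxyl may open the new epoxide across the ring. Fallback that moves the epoxidation ahead of deprotection and lactonisation, so the lactone never meets base and the bulky silyl ethers shield C6=C7 and C15=C17: the same ketone/KHSO5 system is applied to 35 to give the 3,4-epoxide F16, Bu4NF gives the epoxy tetraol F17, and MnO2 closes the lactone as the last, neutral step to give 40.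

## Further compounds

F1 | step 20 | (1R,14S)-diastereomer of 32 (cembrane locants; C8 unchanged) | O[C@@H]1C#CCCC[C@](C)(O[Si](CC)(CC)CC)/C=C\C/C(C)=C/C[C@@H]1C(=C)CO[Si](C)(C)C(C)(C)C
F2 | step 20 | (S)-2-methoxy-2-phenylacetate of 32 | CO[C@H](C(=O)O[C@H]1C#CCCC[C@](C)(O[Si](CC)(CC)CC)/C=C\C/C(C)=C/C[C@H]1C(=C)CO[Si](C)(C)C(C)(C)C)c1ccccc1
F3 | step 20 | (S)-2-methoxy-2-phenylacetate of F1 | CO[C@H](C(=O)O[C@@H]1C#CCCC[C@](C)(O[Si](CC)(CC)CC)/C=C\C/C(C)=C/C[C@@H]1C(=C)CO[Si](C)(C)C(C)(C)C)c1ccccc1
F4 | step 19 | (3S)-3-methyl-3-(triethylsilyloxy)non-1-en-7-yne | C=C[C@@](C)(O[Si](CC)(CC)CC)CCCC#CC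
F5 | step 19 | (2S)-2-methyl-2-(triethylsilyloxy)oct-6-ynal | O=C[C@@](C)(O[Si](CC)(CC)CC)CCCC#CC
F6 | step 19 | methyl-capped Z-olefin (27 with CH3 in place of CH2OH) | CC#CCCC[C@](C)(O[Si](CC)(CC)CC)/C=C\C/C(C)=C/C/C=C(/CO[Si](C)(C)C(C)(C)C)CO[Si](CC)(CC)CC
F7 | step 19 | C17 allylic alcohol from F6 | CC#CCCC[C@](C)(O[Si](CC)(CC)CC)/C=C\C/C(C)=C/C/C=C(/CO[Si](C)(C)C(C)(C)C)CO
F8 | step 19 | but-2-ynyl ether of F7 (diyne for ring-closing alkyne metathesis) | CC#CCCC[C@](C)(O[Si](CC)(CC)CC)/C=C\C/C(C)=C/C/C=C(/CO[Si](C)(C)C(C)(C)C)COCC#CC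
F9 | step 23 | (12Z)-12-iodo allylic alcohol from 32 (iodine cis to C14) | O[C@H]1/C=C(\I)CCC[C@](C)(O[Si](CC)(CC)CC)/C=C\C/C(C)=C/C[C@H]1C(=C)CO[Si](C)(C)C(C)(C)C
F10 | step 23 | (12E)-12-methyl allylic alcohol (methyl cis to C14) | O[C@H]1/C=C(\C)CCC[C@](C)(O[Si](CC)(CC)CC)/C=C\C/C(C)=C/C[C@H]1C(=C)CO[Si](C)(C)C(C)(C)C
F11 | step 23 | threo 12,13-epoxy-12-methyl alcohol | O[C@H]1[C@@H]2O[C@@]2(C)CCC[C@](C)(O[Si](CC)(CC)CC)/C=C\C/C(C)=C/C[C@H]1C(=C)CO[Si](C)(C)C(C)(C)C
F12 | step 25 | 13,14-acetonide of 35 | CC2(C)O[C@H]1[C@H](O2)[C@@H](C)CCC[C@](C)(O[Si](CC)(CC)CC)/C=C\C/C(C)=C/C[C@H]1C(=C)CO[Si](C)(C)C(C)(C)C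
F13 | step 25 | desilylated acetonide (C8 and C16 hydroxyls free) | CC2(C)O[C@H]1[C@H](O2)[C@@H](C)CCC[C@](C)(O)/C=C\C/C(C)=C/C[C@H]1C(=C)CO
F14 | step 25 | C16 enal of F13 | CC2(C)O[C@H]1[C@H](O2)[C@@H](C)CCC[C@](C)(O)/C=C\C/C(C)=C/C[C@H]1C(=C)C=O
F15 | step 25 | C16 acrylic acid of F13 | CC2(C)O[C@H]1[C@H](O2)[C@@H](C)CCC[C@](C)(O)/C=C\C/C(C)=C/C[C@H]1C(=C)C(=O)O
F16 | step 26 | (3R,4R)-3,4-epoxide of 35 | O[C@H]1[C@H](O)[C@@H](C)CCC[C@](C)(O[Si](CC)(CC)CC)/C=C\C[C@@]2(C)O[C@@H]2C[C@H]1C(=C)CO[Si](C)(C)C(C)(C)C
F17 | step 26 | (3R,4R)-3,4-epoxy tetraol (desilylated F16) | O[C@H]1[C@H](O)[C@@H](C)CCC[C@](C)(O)/C=C\C[C@@]2(C)O[C@@H]2C[C@H]1C(=C)CO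
A1 | alternative 1 | cis-fused bicyclic iodolactone (6-iodohexahydro-2H-cyclopenta[b]furan-2-one, iodine trans to the ring oxygen) | O=C1C[C@@H]2CC[C@@H](I)[C@@H]2O1
A2 | alternative 1 | (S)-2-(cyclopent-2-en-1-yl)acetic acid | OC(=O)C[C@@H]1CCC=C1
A3 | alternative 2 | trans-epoxy alkyne with dimethyl acetal and isopropenyl group (C13–C1–C7 fragment) | C#CC[C@@]1(C)O[C@@H]1C[C@H](CC(OC)OC)C(C)=C
A4 | alternative 2 | (R)-limonene | CC1=CC[C@@H](CC1)C(C)=C
A5 | alternative 3 | 14-membered lactone-fused ring with Z-alkene, free C8 hydroxyl, C3=C4 alkene and C13 p-methoxybenzyl ether | O=C1C[C@@H]2C/C=C(C)/C/C=C\[C@@](C)(O)CCC[C@H](C)[C@@H](OCc3ccc(OC)cc3)[C@@H]2O1
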